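**Assumption:** Bisoflavolin K has no stereocentre and no hindered axis (the diaryl ether rotates freely), so the target is achiral and no stereocontrol is needed.

## Retrosynthetic overview

1. Last step: remove two benzyl ethers (O7 of each chromone) with BCl3.
2. Key disconnection: the diaryl ether C3′–O bond. It is made by a new rhodium-carbene O–H insertion between an ortho-quinone diazide on ring B of the daidzein half and the 4′-OH of the 8-chlorodaidzein half; the neighbouring 4′-OH of the first half emerges free in the same event.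
3. Quinone diazide ⇐ aminophenol ⇐ nitrophenol ⇐ O7-benzyl daidzein; nitration ortho to the free 4′-OH fixes the regiochemistry.
4. Ring order: both pyranone rings are built first, each by one-pot Friedel–Crafts acylation/formylative annulation of (4-hydroxyphenyl)acetic acid with resorcinol or 2-chlororesorcinol (chlorine enters with the latter). The diaryl ether joining the two isoflavones is formed last.

## Route

Step 1
Reactants: 1 resorcinol; 2 (4-hydroxyphenyl)acetic acid
Product: 4 daidzein (7-hydroxy-3-(4-hydroxyphenyl)-4H-chromen-4-one), via trihydroxydeoxybenzoin 3 (not isolated)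
Conditions: BF3·OEt2 (solvent), 85 °C, 2 h; then DMF, MsCl, 70 °C, 2 h; H2O
Reagents that add atoms: N,N-dimethylformamide, CN(C)C=O
Why: BF3-mediated Friedel–Crafts acylation of resorcinol at C4 gives the deoxybenzoin, whose methylene is formylated by the DMF/MsCl Vilsmeier-type reagent and closes onto the ortho-OH with loss of dimethylamine (deoxybenzoin route to isoflavones); no stereocentre is formed.

Step 2
Reactants: 4 daidzein
Product: 5 benzyldaidzein (7-benzyloxy-3-(4-hydroxyphenyl)-4H-chromen-4-one)
Conditions: BnBr (1.05 equiv), K2CO3 (1.1 equiv), DMF, 25 °C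
Reagents that add atoms: benzyl bromide, BrCc1ccccc1
Why: Williamson etherification under pKa control; the 7-OH, conjugated to the C4 carbonyl, is about two pKa units more acidic than the 4′-OH, so one equivalent of carbonate forms and benzylates only the 7-phenoxide.

Step 3
Reactants: 5 benzyldaidzein
Product: 6 nitrophenol (7-benzyloxy-3-(4-hydroxy-3-nitrophenyl)-4H-chromen-4-one)
Conditions: HNO3 (65%, 1.05 equiv), AcOH–CH2Cl2, 15 °C
Reagents that add atoms: nitric acid, O[N+](=O)[O-]
Why: Electrophilic aromatic nitration takes place on the only free-phenol ring, ortho to the 4′-OH because para is blocked, while the carbonyl-deactivated ring A and the benzyl group resist one equivalent of dilute acid.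

Step 4
Reactants: 6 nitrophenol
Product: 7 aminophenol (3-(3-amino-4-hydroxyphenyl)-7-benzyloxy-4H-chromen-4-one)
Conditions: Fe powder, AcOH, EtOH–H2O, 60 °C, N2; used promptly
Reagents that add atoms: none
Why: Béchamp-type dissolving-metal reduction by zerovalent iron converts the nitro group into the amine without touching the chromone enone or the benzyl ether.

Step 5
Reactants: 7 aminophenol
Product: 8 ortho-quinone diazide (2-diazonio-4-(7-benzyloxy-4-oxo-4H-chromen-3-yl)phenolate)
Conditions: NaNO2, aq. HCl, THF, 0 °C; then NaHCO3 to pH 7, CH2Cl2 extraction, Na2SO4 and 4 Å MS, dark, kept cold in solution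
Reagents that add atoms: sodium nitrite, [Na+].[O-]N=O
Why: Diazotisation of the ortho-aminophenol gives the diazonium salt, which loses HCl on neutralisation to the neutral, extractable diazonium phenolate (ortho-quinone diazide).

Step 6
Reactants: 9 chlororesorcinol (2-chlorobenzene-1,3-diol); 2 (4-hydroxyphenyl)acetic acid
Product: 11 chlorodaidzein (8-chloro-7-hydroxy-3-(4-hydroxyphenyl)-4H-chromen-4-one), via chlorodeoxybenzoin 10 (not isolated)
Conditions: BF3·OEt2 (solvent), 90 °C, 3 h; then DMF, MsCl, 80 °C, 2 h; H2O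
Reagents that add atoms: N,N-dimethylformamide, CN(C)C=O
Why: The same Friedel–Crafts acylation/formylative annulation; 2-chlororesorcinol is mirror-symmetric, so acylation at C4 or C6 gives one deoxybenzoin, and closure through the OH flanked by acyl and Cl places Cl at C8 and the remaining OH at C7.

Step 7
Reactants: 11 chlorodaidzein
Product: 12 benzylchlorodaidzein (7-benzyloxy-8-chloro-3-(4-hydroxyphenyl)-4H-chromen-4-one)
Conditions: BnBr (1.05 equiv), K2CO3 (1.1 equiv), DMF, 25 °C
Reagents that add atoms: benzyl bromide, BrCc1ccccc1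
Why: Williamson etherification under pKa control; the 7-OH, acidified further by the ortho chlorine, is deprotonated and benzylated selectively, leaving the 4′-OH free for the coupling.

Step 8
Reactants: 8 ortho-quinone diazide; 12 benzylchlorodaidzein (1.5 equiv)
Product: 13 dibenzyl bisoflavolin K (7-benzyloxy-3-[4-({5-[7-benzyloxy-4-oxo-4H-chromen-3-yl]-2-hydroxyphenyl}oxy)phenyl]-8-chloro-4H-chromen-4-one)
Conditions: Rh2(OAc)4 (2 mol%), 4 Å MS, CH2Cl2, 30 °C, dark, 8 added by syringe pump over 4 h
Reagents that add atoms: none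
Why: Proposed new method: Rh2(OAc)4 expels N2 from the ortho-quinone diazide to give an electrophilic divalent-rhodium quinoid carbene at C3′ (a masked 2-oxidoaryl cation); the 4′-OH of 12 adds to form an oxonium ylide, and proton transfer to the adjacent oxygen with Rh–C cleavage aromatises directly to the 2-aryloxyphenol, so the ether lands only on the carbon that carried nitrogen and the neighbouring oxygen appears as the free 4′-OH with no stereocentre formed; the closest known reaction types are rhodium-carbene O–H insertion of α-diazo ketones into phenols and carbene transfer from quinone diazides, not yet shown for a benzenoid ortho-quinone diazide as the electrophile of a catechol mono-aryl ether synthesis.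

Step 9
Reactants: 13 dibenzyl bisoflavolin K
Product: 14 bisoflavolin K (8-chloro-7-hydroxy-3-(4-{2-hydroxy-5-[7-hydroxy-4-oxo-4H-chromen-3-yl]phenoxy}phenyl)-4H-chromen-4-one)
Conditions: BCl3 (6 equiv), C6HMe5 (8 equiv), CH2Cl2, −78 → −40 °C; then MeOH, H2O
Reagents that add atoms: none
Why: Lewis-acid debenzylation; BCl3 ionises both aryl benzyl ethers at low temperature and pentamethylbenzene traps the benzyl cation by Friedel–Crafts alkylation, sparing the aryl chloride, the chromone double bonds and the diaryl ether that hydrogenolysis could endanger.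

## Compound list

1 | resorcinol (benzene-1,3-diol) | Oc1cccc(O)c1 | starting material
2 | (4-hydroxyphenyl)acetic acid | OC(=O)Cc1ccc(O)cc1 | starting material
3 | trihydroxydeoxybenzoin, 1-(2,4-dihydroxyphenyl)-2-(4-hydroxyphenyl)ethan-1-one | O=C(Cc1ccc(O)cc1)c1ccc(O)cc1O | intermediate (not isolated)
4 | daidzein, 7-hydroxy-3-(4-hydroxyphenyl)-4H-chromen-4-one | O=c1c(-c2ccc(O)cc2)coc2cc(O)ccc12 | intermediate
5 | benzyldaidzein, 7-(benzyloxy)-3-(4-hydroxyphenyl)-4H-chromen-4-one | O=c1c(-c2ccc(O)cc2)coc2cc(OCc3ccccc3)ccc12 | intermediate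
6 | nitrophenol, 7-(benzyloxy)-3-(4-hydroxy-3-nitrophenyl)-4H-chromen-4-one | O=c1c(-c2ccc(O)c([N+](=O)[O-])c2)coc2cc(OCc3ccccc3)ccc12 | intermediate
7 | aminophenol, 3-(3-amino-4-hydroxyphenyl)-7-(benzyloxy)-4H-chromen-4-one | O=c1c(-c2ccc(O)c(N)c2)coc2cc(OCc3ccccc3)ccc12 | intermediate
8 | ortho-quinone diazide, 2-diazonio-4-[7-(benzyloxy)-4-oxo-4H-chromen-3-yl]phenolate | O=c1c(-c2ccc([O-])c([N+]#N)c2)coc2cc(OCc3ccccc3)ccc12 | intermediate
9 | chlororesorcinol, 2-chlorobenzene-1,3-diol | Oc1cccc(O)c1Cl | starting material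
10 | chlorodeoxybenzoin, 1-(3-chloro-2,4-dihydroxyphenyl)-2-(4-hydroxyphenyl)ethan-1-one | O=C(Cc1ccc(O)cc1)c1ccc(O)c(Cl)c1O | intermediate (not isolated)
11 | chlorodaidzein, 8-chloro-7-hydroxy-3-(4-hydroxyphenyl)-4H-chromen-4-one | O=c1c(-c2ccc(O)cc2)coc2c(Cl)c(O)ccc12 | intermediate
12 | benzylchlorodaidzein, 7-(benzyloxy)-8-chloro-3-(4-hydroxyphenyl)-4H-chromen-4-one | O=c1c(-c2ccc(O)cc2)coc2c(Cl)c(OCc3ccccc3)ccc12 | intermediate
13 | dibenzyl bisoflavolin K, 7-(benzyloxy)-3-[4-({5-[7-(benzyloxy)-4-oxo-4H-chromen-3-yl]-2-hydroxyphenyl}oxy)phenyl]-8-chloro-4H-chromen-4-one | O=c1c(-c2ccc(O)c(Oc3ccc(-c4coc5c(Cl)c(OCc6ccccc6)ccc5c4=O)cc3)c2)coc2cc(OCc3ccccc3)ccc12 | intermediate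
14 | bisoflavolin K, 8-chloro-7-hydroxy-3-(4-{2-hydroxy-5-[7-hydroxy-4-oxo-4H-chromen-3-yl]phenoxy}phenyl)-4H-chromen-4-one | O=c1c(-c2ccc(O)c(Oc3ccc(-c4coc5c(Cl)c(O)ccc5c4=O)cc3)c2)coc2cc(O)ccc12 | target

## Step count and risk

Total steps: 9. Longest linear sequence: 7 (steps 1, 2, 3, 4, 5, 8, 9); the chlorinated half adds steps 6 and 7.

**Most likely to fail, first: step 8 (the proposed new O–H insertion).** The quinoid carbene may undergo Wolff ring contraction, 8 may azo-couple with 12, or the hindered product phenol may insert a second carbene. The fallback uses known Ullmann chemistry, sets out from 5 (with 12 as the partner) and comes back to the route at 14. Iodinate 5 ortho to the phenol (NIS, cat. TFA, MeCN, 0 °C) to give the iodophenol 7-(benzyloxy)-3-(4-hydroxy-3-iodophenyl)-4H-chromen-4-one F1. Benzylate the 4′-OH (BnBr, K2CO3, DMF) to give the aryl iodide 7-(benzyloxy)-3-[4-(benzyloxy)-3-iodophenyl]-4H-chromen-4-one F2. Couple F2 with phenol 12 by copper-catalysed Ullmann etherification (CuI, picolinic acid, K3PO4, DMSO, 90 °C) to give tribenzyl bisoflavolin K F3. Remove all three benzyl groups under the conditions of step 9 to reach 14.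

**Second: step 6 (one-pot acylation/annulation on the less nucleophilic, hindered 2-chlororesorcinol).** The fallback changes the disconnection to a C3–aryl Suzuki coupling, sets out from 9 and comes back at 12, bypassing 10 and 11.
- Acetylate 9 (AcOH, BF3·OEt2, 90 °C) to give 1-(3-chloro-2,4-dihydroxyphenyl)ethan-1-one F4.
- Benzylate the non-chelated 4-OH (BnBr, K2CO3, acetone) to give 1-[4-(benzyloxy)-3-chloro-2-hydroxyphenyl]ethan-1-one F5.
- Condense with DMF dimethyl acetal (toluene, 90 °C) to give the enaminone (E)-1-[4-(benzyloxy)-3-chloro-2-hydroxyphenyl]-3-(dimethylamino)prop-2-en-1-one F6.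
- Cyclise with iodine (I2, CHCl3, 25 °C) to give the iodochromone 7-(benzyloxy)-8-chloro-3-iodo-4H-chromen-4-one F7.
- Couple F7 with commercial (4-hydroxyphenyl)boronic acid (Pd(PPh3)4, Na2CO3, DME–H2O, 80 °C) to give 12; the C8 chloride is inert under these conditions.

**Third: step 3 (nitration; possible ring A nitration, dinitration or oxidation).** The fallback replaces electrophilic nitration by azo coupling and reductive cleavage, sets out from 5 and comes back at 7, bypassing 6. Prepare benzenediazonium chloride F8 from aniline (NaNO2, aq. HCl, 0 °C). Couple it with the phenoxide of 5 (aq. NaOH–THF, pH 9–10, 0 °C); only the free-phenol ring reacts, ortho to the OH, giving the azo phenol 7-(benzyloxy)-3-{4-hydroxy-3-[(E)-phenyldiazenyl]phenyl}-4H-chromen-4-one F9. Cleave the N=N bond with Na2S2O4 (aq. EtOH, 70 °C) to give 7.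

## Further compounds

F1 | step 8 | 7-(benzyloxy)-3-(4-hydroxy-3-iodophenyl)-4H-chromen-4-one | O=c1c(-c2ccc(O)c(I)c2)coc2cc(OCc3ccccc3)ccc12
F2 | step 8 | 7-(benzyloxy)-3-[4-(benzyloxy)-3-iodophenyl]-4H-chromen-4-one | O=c1c(-c2ccc(OCc3ccccc3)c(I)c2)coc2cc(OCc3ccccc3)ccc12
F3 | step 8 | tribenzyl bisoflavolin K, 7-(benzyloxy)-3-[4-({2-(benzyloxy)-5-[7-(benzyloxy)-4-oxo-4H-chromen-3-yl]phenyl}oxy)phenyl]-8-chloro-4H-chromen-4-one | O=c1c(-c2ccc(OCc3ccccc3)c(Oc3ccc(-c4coc5c(Cl)c(OCc6ccccc6)ccc5c4=O)cc3)c2)coc2cc(OCc3ccccc3)ccc12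
F4 | step 6 | 1-(3-chloro-2,4-dihydroxyphenyl)ethan-1-one | CC(=O)c1ccc(O)c(Cl)c1O
F5 | step 6 | 1-[4-(benzyloxy)-3-chloro-2-hydroxyphenyl]ethan-1-one | CC(=O)c1ccc(OCc2ccccc2)c(Cl)c1O
F6 | step 6 | (E)-1-[4-(benzyloxy)-3-chloro-2-hydroxyphenyl]-3-(dimethylamino)prop-2-en-1-one | CN(C)/C=C/C(=O)c1ccc(OCc2ccccc2)c(Cl)c1O
F7 | step 6 | 7-(benzyloxy)-8-chloro-3-iodo-4H-chromen-4-one | O=c1c(I)coc2c(Cl)c(OCc3ccccc3)ccc12
F8 | step 3 | benzenediazonium chloride | N#[N+]c1ccccc1.[Cl-]
F9 | step 3 | 7-(benzyloxy)-3-{4-hydroxy-3-[(E)-phenyldiazenyl]phenyl}-4H-chromen-4-one | O=c1c(-c2ccc(O)c(/N=N/c3ccccc3)c2)coc2cc(OCc3ccccc3)ccc12
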